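Q comes late.

    Q ⇌ G, rate k1*([Q] - [G]/K1) per volume of the first phase (K1 = 0.34, k1 = 0.063 /s)
    L + Q → L.Q (k2 = 0.060 /M/s)
    2 L → L2 (k3 = 0.089 /M/s)
    Q → Z (k4 = 2.1 × 10⁻⁴ /s)

L 2.0 M; G 2.60 M; time 1.0 min; volume of the second phase over the first 2.0

- in percentages every species weighs as the L in it: one L2 counts as two
- a doubled species enters its step squared and goes two at a time
- in the second phase: G; everything else is in the first
- charges count per volume of the first phase; a concentration in a rate is the amount of a species over the volume of its own phase; every rate counts per litre of the first phase
- run time (flask): 1.0 min

- the L.Q standing at 1.0 min, as a percentage of the L charged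
- the change that raises the amount of L.Q at 1.0 min, in percent of the L charged most ("none" if none brings more than 2 percentage points) (birch / maple / none)
- amount of L.Q at 1.0 min, in percent of the L charged, after birch

Your hunch that L is lost before Q stands holds up in the reckoning. The two steps that use L run level where L equals k2 times Q over twice k3; call this the tie level. While Q stands steady, capture is pseudo-first-order in L, and the share of falling L that becomes L.Q is tie level over tie level plus L. Summed, this gives L.Q as tie level times ln(1 + starting L / tie level).

If G merely shares out by partition, Q stands at 1.55 M. It gets halfway there in 4.45 s, which is longer than the first half-life of L, 2.81 s. So the count starts at that moment, with L, reckoned through dimerisation by itself, at 0.774 M.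

A first pass gives 0.474 M of L.Q. The correction takes this out of the supply, so the reckoned Q is 1.27 M and the tie level is 0.426 M. That makes y about 22.1 %. Birch halves the wait, so L starts at 1.12 M, giving 27.4 %. Maple, taken roughly as doubling the tie level with the wait unchanged, gives 27.5 %, a slender reckoned lead.

The forecast says 24 %, above the 22.1 % reckoned here, with 27.5 % after birch and maple as best, on the ground that “doubling G roughly doubles both the supply rate and the Q level”.

The simulation gives 23.8 %, 28.0 % after birch and maple as best, with maple gaining 8.5 percentage points, more than the 4.2 points of birch. The reckoned gains were 5.4 points for maple and 5.3 points for birch.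

In this flask, counting up to the asked time, half of the L2 turnover was done by 1.75 s, half of the uptake of G by 0.0866 min and half of the L.Q turnover by 0.163 min. L stood at 0.559 M at 0.100 min, above the reckoned tie level, and at 0.0481 M at 0.500 min, below it, when Q stood at 1.25 M. In the flask with 1.2 M of L, the same tie level and wait start L at 0.615 M and give 31.7 %; the simulation gives 33.7 %.

The rate constants are those of an exercise; the run is a simulation.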